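**Retrosynthetic overview**
- The five-membered carbocycle is closed last. One palladium cascade joins a ring A bromo-alkyne, the tosylhydrazone of a ring B aldehyde and a methylboron reagent.
- In that cascade the former aldehyde carbon of ring B reacts with reversed polarity (diazo/carbene carbon). It bonds first to the ring A carbon that carried bromine, then to the alkyne (5-exo-dig); methyl capture completes the isopropylidene. A chiral ligand is meant to set the methine.
- Ring A piece: 2-bromo-6-hydroxybenzaldehyde, chloromethylation para to the phenol, then copper alkynylation with propyne.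
- Ring B piece: a catechol aldehyde and an (R)-epoxy tosylate (Sharpless epoxidation of prenol). O-alkylation followed by 6-exo epoxide opening with inversion closes the 1,4-dioxane ring and sets its stereocentre.
- Ring order: dioxane ring first (step 5), indane five-membered ring last (step 7); both benzene rings are bought.

Assumption: the SMILES is read as (S) at the indane methine and (S) at the dioxane carbon; the three starting materials and propyne are treated as catalogue chemicals.

**Route**

Step 1
Reactants: 1 2-bromo-6-hydroxybenzaldehyde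
Product: 2 2-bromo-3-(chloromethyl)-6-hydroxybenzaldehyde
Conditions: (CH2O)n, conc. HCl, ZnCl2 (cat.), 50 °C
Reagents that add atoms: formaldehyde (as paraformaldehyde) C=O; hydrogen chloride Cl
Why: Blanc chloromethylation; the electrophile should enter para to the phenol (meta to the aldehyde), the site that gives 5-(chloromethyl)salicylaldehyde from salicylaldehyde itself, and HCl turns the benzylic alcohol into the chloride; no stereocentre.

Step 2
Reactants: 2 2-bromo-3-(chloromethyl)-6-hydroxybenzaldehyde
Product: 3 2-bromo-3-(but-2-yn-1-yl)-6-hydroxybenzaldehyde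
Conditions: propyne (5 equiv), copper iodide CuI (10 mol %), iPr2NEt, MeCN, 0 °C to rt, slow addition of 2
Reagents that add atoms: propyne CC#C
Why: Copper-catalysed coupling of a benzylic chloride with a terminal alkyne (copper acetylide substitution, helped by the quinone methide that a para-hydroxybenzyl chloride forms); slow addition keeps the quinone methide dilute and the tertiary amine cannot condense with the aldehyde; no stereocentre.

Step 3
Reactants: 4 3-bromo-2-hydroxy-5-methylbenzaldehyde
Product: 5 2,3-dihydroxy-5-methylbenzaldehyde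
Conditions: NaOH (aq, 8 equiv), copper powder (Cu, cat.), reflux, N2; then HCl
Reagents that add atoms: sodium hydroxide [Na+].[OH-]
Why: Copper-mediated hydrolysis of an ortho-bromophenol (Ullmann-type hydroxylation, the reaction that converts 5-bromovanillin into 5-hydroxyvanillin); the phenoxide aldehyde resists Cannizzaro reaction; no stereocentre.

Step 4
Reactants: 6 3-methylbut-2-en-1-ol (prenol)
Product: 8 [(2R)-3,3-dimethyloxiran-2-yl]methyl 4-methylbenzenesulfonate, via epoxy alcohol 7 (not isolated)
Conditions: Ti(OiPr)4 (5 mol %), D-(−)-diethyl tartrate (7 mol %), t-BuOOH, 4 Å MS, CH2Cl2, −20 °C; P(OMe)3; then TsCl, Et3N, DMAP (cat.), −10 °C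
Reagents that add atoms: tert-butyl hydroperoxide CC(C)(C)OO; p-toluenesulfonyl chloride Cc1ccc(cc1)S(=O)(=O)Cl
Why: Sharpless asymmetric epoxidation; the D-tartrate catalyst gives the (R)-epoxide (about 90–94 % ee expected), and in-situ tosylation avoids isolating the water-soluble epoxy alcohol.

Step 5
Reactants: 5 2,3-dihydroxy-5-methylbenzaldehyde; 8 [(2R)-3,3-dimethyloxiran-2-yl]methyl 4-methylbenzenesulfonate
Product: 10 (3S)-3-(2-hydroxypropan-2-yl)-7-methyl-2,3-dihydro-1,4-benzodioxine-5-carbaldehyde, via epoxy ether 9 (not isolated)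
Conditions: NaH (2.1 equiv), DMSO, 20 °C; add 8; then 70 °C
Reagents that add atoms: none
Why: Dianion O-alkylation then 6-exo-tet epoxide opening; in the disodium salt the 3-oxide (not chelated to the aldehyde) is the better nucleophile and displaces the primary tosylate, then the remaining phenoxide opens the epoxide at its CH carbon with inversion, so (R) becomes the (S) dioxane centre.

Step 6
Reactants: 10 (3S)-3-(2-hydroxypropan-2-yl)-7-methyl-2,3-dihydro-1,4-benzodioxine-5-carbaldehyde
Product: 11 N'-{(E)-[(3S)-3-(2-hydroxypropan-2-yl)-7-methyl-2,3-dihydro-1,4-benzodioxin-5-yl]methylidene}-4-methylbenzenesulfonohydrazide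
Conditions: TsNHNH2, MeOH, 50 °C, then 0 °C (crystallise)
Reagents that add atoms: p-toluenesulfonyl hydrazide Cc1ccc(cc1)S(=O)(=O)NN
Why: Hydrazone condensation; crystallisation should also raise the enantiomeric purity carried from step 4.

Step 7
Reactants: 3 2-bromo-3-(but-2-yn-1-yl)-6-hydroxybenzaldehyde; 11 tosylhydrazone of the ring B aldehyde
Product: 13 diaporindene H, via aryldiazomethane 12 (not isolated)
Conditions: Pd2(dba)3 (2.5 mol %), chiral sulfinamide–monophosphine ligand (Sadphos type, 6 mol %, antipode chosen to give the S methine), MeB(OH)2 (3 equiv), Cs2CO3 (4 equiv), 1,4-dioxane/H2O 20:1, 80 °C, slow addition of 11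
Reagents that add atoms: methylboronic acid CB(O)O
Why: Proposed new method: base converts 11 into diazo compound 12, so the former aldehyde carbon acts with reversed polarity as a nucleophilic diazo/carbene carbon and binds the aryl–palladium bromide formed from 3; aryl migration (carbene migratory insertion, Barluenga-type coupling) gives a diarylmethyl–palladium species without β-hydrogen, which adds syn across the tethered butyne (5-exo-dig; direct aryl–alkyne insertion would need a strained 4-exo closure) to an alkenyl–palladium that is methylated by Suzuki-type transmetalation, giving the isopropylidene with no E/Z issue; the chiral ligand is meant to set the (S) methine at the insertion/diarylmethyl–palladium stage and the other epimer is a separable diastereomer; 3 reacts as its cesium phenoxide, which makes its aldehyde a poor electrophile; closest known chemistry is palladium tosylhydrazone/aryl halide cascades ending in intramolecular carbopalladation and enantioselective three-component tosylhydrazone–aryl bromide couplings that give gem-diarylmethine stereocentres with sulfinamide–phosphine ligands.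

**Compound list**

1 | 2-bromo-6-hydroxybenzaldehyde | O=Cc1c(O)cccc1Br | starting material
2 | 2-bromo-3-(chloromethyl)-6-hydroxybenzaldehyde | O=Cc1c(O)ccc(CCl)c1Br | intermediate
3 | 2-bromo-3-(but-2-yn-1-yl)-6-hydroxybenzaldehyde | CC#CCc1ccc(O)c(C=O)c1Br | intermediate
4 | 3-bromo-2-hydroxy-5-methylbenzaldehyde | Cc1cc(Br)c(O)c(C=O)c1 | starting material
5 | 2,3-dihydroxy-5-methylbenzaldehyde | Cc1cc(O)c(O)c(C=O)c1 | intermediate
6 | 3-methylbut-2-en-1-ol (prenol) | CC(C)=CCO | starting material
7 | [(2R)-3,3-dimethyloxiran-2-yl]methanol (formed in the flask) | OC[C@H]1OC1(C)C | intermediate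
8 | [(2R)-3,3-dimethyloxiran-2-yl]methyl 4-methylbenzenesulfonate | Cc1ccc(cc1)S(=O)(=O)OC[C@H]1OC1(C)C | intermediate
9 | 2-hydroxy-5-methyl-3-{[(2R)-3,3-dimethyloxiran-2-yl]methoxy}benzaldehyde (formed in the flask as its sodium phenoxide) | Cc1cc(OC[C@H]2OC2(C)C)c(O)c(C=O)c1 | intermediate
10 | (3S)-3-(2-hydroxypropan-2-yl)-7-methyl-2,3-dihydro-1,4-benzodioxine-5-carbaldehyde | Cc1cc(C=O)c2O[C@H](C(C)(C)O)COc2c1 | intermediate
11 | N'-{(E)-[(3S)-3-(2-hydroxypropan-2-yl)-7-methyl-2,3-dihydro-1,4-benzodioxin-5-yl]methylidene}-4-methylbenzenesulfonohydrazide | Cc1ccc(cc1)S(=O)(=O)N/N=C/c1cc(C)cc2c1O[C@H](C(C)(C)O)CO2 | intermediate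
12 | 2-[(2S)-8-(diazomethyl)-6-methyl-2,3-dihydro-1,4-benzodioxin-2-yl]propan-2-ol (formed in the flask) | [N-]=[N+]=Cc1cc(C)cc2c1O[C@H](C(C)(C)O)CO2 | intermediate
13 | diaporindene H, (3S)-5-hydroxy-3-[(3S)-3-(2-hydroxypropan-2-yl)-7-methyl-2,3-dihydro-1,4-benzodioxin-5-yl]-2-(propan-2-ylidene)-2,3-dihydro-1H-indene-4-carbaldehyde | CC(C)=C1Cc2ccc(O)c(C=O)c2[C@H]1c1cc(C)cc2c1O[C@H](C(C)(C)O)CO2 | target

**Step count**

Total steps: 7. Longest linear sequence: 4 steps (4 → 5 → 10 → 11 → 13, or equally 6 → 8 → 10 → 11 → 13).

**Steps most likely to fail, with fallbacks**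

Step 7 is the main risk: ligand control at the methine, and methyl capture in competition with other palladium pathways, are untested on this substrate. The fallback sets out from chloride 2 and hydrazone 11 and returns at 13. Nitromethane in large excess with K2CO3 at 0 °C adds to the quinone methide of 2 and gives 2-bromo-6-hydroxy-3-(2-nitroethyl)benzaldehyde F1. Zerovalent palladium with a chiral bisphosphine and Cs2CO3 then couples F1 with 11; the same carbene insertion is now followed by attack of the tethered nitronate carbon on the η3-benzyl palladium (asymmetric benzylic alkylation). This closes the ring to (3S)-5-hydroxy-3-[(3S)-3-(2-hydroxypropan-2-yl)-7-methyl-2,3-dihydro-1,4-benzodioxin-5-yl]-2-nitro-2,3-dihydro-1H-indene-4-carbaldehyde F2, a mixture at the nitro carbon. The nitronate of F2 (LiOMe, DMSO) is coupled with 2-bromo-2-nitropropane under light (Kornblum radical-chain substitution) to the vicinal dinitro compound (3S)-5-hydroxy-3-[(3S)-3-(2-hydroxypropan-2-yl)-7-methyl-2,3-dihydro-1,4-benzodioxin-5-yl]-2-nitro-2-(2-nitropropan-2-yl)-2,3-dihydro-1H-indene-4-carbaldehyde F3. Na2S·9H2O in DMF (or Bu3SnH/AIBN) then removes both nitro groups and gives the isopropylidene of 13 without acid or strong base.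

Step 5 is the second risk: if the chelated phenoxide alkylates first, the regioisomeric dioxane results. The fallback fixes the regiochemistry by substitution pattern; it sets out from 4 (using 8) and returns at 10. Allyl bromide and K2CO3 give 2-(allyloxy)-3-bromo-5-methylbenzaldehyde F4. Baeyer–Villiger/Dakin oxidation (mCPBA, then K2CO3/MeOH) gives 2-(allyloxy)-3-bromo-5-methylphenol F5, whose only free phenol is alkylated with 8 (K2CO3, DMF) to 2-(allyloxy)-1-bromo-5-methyl-3-{[(2R)-3,3-dimethyloxiran-2-yl]methoxy}benzene F6. Pd(PPh3)4 with K2CO3 in MeOH removes the allyl group and the freed phenoxide opens the epoxide (6-exo, inversion) to 2-[(2S)-8-bromo-6-methyl-2,3-dihydro-1,4-benzodioxin-2-yl]propan-2-ol F7. n-BuLi (2.2 equiv, THF, −78 °C) followed by DMF gives 10.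

Step 1 is the third risk: the site next to bromine may react sluggishly, and ortho attack or diarylmethane formation may compete. The fallback sets out from 1 and returns at 2. Iodination para to the phenol (NIS, TsOH cat., MeCN) gives 2-bromo-6-hydroxy-3-iodobenzaldehyde F8, whose isomers are easily separated. Stille coupling at the C–I bond with Bu3SnCH2OH (Pd(PPh3)4, dioxane, 90 °C) gives 2-bromo-6-hydroxy-3-(hydroxymethyl)benzaldehyde F9, and conc. HCl converts this para-hydroxybenzyl alcohol into 2.

**Further compounds**

F1 | step 7 | 2-bromo-6-hydroxy-3-(2-nitroethyl)benzaldehyde | O=Cc1c(O)ccc(CC[N+](=O)[O-])c1Br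
F2 | step 7 | (3S)-5-hydroxy-3-[(3S)-3-(2-hydroxypropan-2-yl)-7-methyl-2,3-dihydro-1,4-benzodioxin-5-yl]-2-nitro-2,3-dihydro-1H-indene-4-carbaldehyde | [O-][N+](=O)C1Cc2ccc(O)c(C=O)c2[C@H]1c1cc(C)cc2c1O[C@H](C(C)(C)O)CO2
F3 | step 7 | (3S)-5-hydroxy-3-[(3S)-3-(2-hydroxypropan-2-yl)-7-methyl-2,3-dihydro-1,4-benzodioxin-5-yl]-2-nitro-2-(2-nitropropan-2-yl)-2,3-dihydro-1H-indene-4-carbaldehyde | CC(C)([N+](=O)[O-])C1([N+](=O)[O-])Cc2ccc(O)c(C=O)c2[C@H]1c1cc(C)cc2c1O[C@H](C(C)(C)O)CO2
F4 | step 5 | 2-(allyloxy)-3-bromo-5-methylbenzaldehyde | C=CCOc1c(Br)cc(C)cc1C=O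
F5 | step 5 | 2-(allyloxy)-3-bromo-5-methylphenol | C=CCOc1c(Br)cc(C)cc1O
F6 | step 5 | 2-(allyloxy)-1-bromo-5-methyl-3-{[(2R)-3,3-dimethyloxiran-2-yl]methoxy}benzene | C=CCOc1c(Br)cc(C)cc1OC[C@H]1OC1(C)C
F7 | step 5 | 2-[(2S)-8-bromo-6-methyl-2,3-dihydro-1,4-benzodioxin-2-yl]propan-2-ol | Cc1cc(Br)c2O[C@H](C(C)(C)O)COc2c1
F8 | step 1 | 2-bromo-6-hydroxy-3-iodobenzaldehyde | O=Cc1c(O)ccc(I)c1Br
F9 | step 1 | 2-bromo-6-hydroxy-3-(hydroxymethyl)benzaldehyde | O=Cc1c(O)ccc(CO)c1Br
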